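**Retrosynthetic overview**
- The enal is made last, by Wittig two-carbon homologation of the aryl aldehyde, which comes from an aryl methyl ester; the free phenol comes from an aryl bromide by borylation and oxidation.
- The 1,4-dioxane ring is closed by intramolecular Cu-catalysed O-arylation of a secondary benzylic alcohol onto one of two equivalent ortho C–Br bonds, so no bond to a stereocentre is broken.
- Key C–C bond (dioxane C2–C3): Evans syn-aldol between 3,4,5-trimethoxybenzaldehyde and the boron enolate of an N-(aryloxyacetyl)oxazolidinone; the syn (threo) adduct already carries the configuration of the trans-(2S,3S) ring.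
- The aryloxyacetyl unit comes from methyl 3,5-dibromo-4-hydroxybenzoate and tert-butyl bromoacetate, with (R)-4-benzyloxazolidin-2-one as chiral controller.
- Ring order: both benzene rings are bought; the dioxane ring is the only ring formed (step 7), after the aldol and before the side-chain work.

Assumption: the SMILES is read as the trans-(2S,3S) isomer, (E)-3-[(2S,3S)-8-hydroxy-2-(hydroxymethyl)-3-(3,4,5-trimethoxyphenyl)-2,3-dihydro-1,4-benzodioxin-6-yl]prop-2-enal, and all five starting materials are taken to be catalogue chemicals.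

**Step 1**
Reactants: 1 methyl 3,5-dibromo-4-hydroxybenzoate; 2 tert-butyl bromoacetate
Product: 3 methyl 3,5-dibromo-4-(2-tert-butoxy-2-oxoethoxy)benzoate
Conditions: K2CO3, DMF, 60 °C
Reagents that add atoms: none
Why: Williamson ether synthesis, in which the acidic 2,6-dibromophenoxide is O-alkylated by the reactive α-bromo ester and the tert-butyl ester keeps the new carboxyl distinct from the aryl methyl ester.

**Step 2**
Reactants: 3 methyl 3,5-dibromo-4-(2-tert-butoxy-2-oxoethoxy)benzoate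
Product: 4 2-[2,6-dibromo-4-(methoxycarbonyl)phenoxy]acetic acid
Conditions: TFA, CH2Cl2, rt
Reagents that add atoms: none
Why: Acidolysis of the tert-butyl ester (E1 loss of isobutene) frees the acetic acid while the methyl benzoate and aryl bromides are inert.

**Step 3**
Reactants: 4 2-[2,6-dibromo-4-(methoxycarbonyl)phenoxy]acetic acid; 5 (R)-4-benzyl-1,3-oxazolidin-2-one
Product: 7 methyl 4-{2-[(4R)-4-benzyl-2-oxo-1,3-oxazolidin-3-yl]-2-oxoethoxy}-3,5-dibromobenzoate, via mixed pivalic anhydride 6 (not isolated)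
Conditions: PivCl, Et3N, THF, −20 °C; then 5, LiCl, −20 °C → rt
Reagents that add atoms: pivaloyl chloride CC(C)(C)C(=O)Cl (its acyl group is in 6 only)
Why: N-acylation of the oxazolidinone through a mixed anhydride, which is attacked at the unhindered aryloxyacetyl carbonyl and not at the pivaloyl carbonyl.

**Step 4**
Reactants: 7 methyl 4-{2-[(4R)-4-benzyl-2-oxo-1,3-oxazolidin-3-yl]-2-oxoethoxy}-3,5-dibromobenzoate; 8 3,4,5-trimethoxybenzaldehyde
Product: 11 (4R)-4-benzyl-3-[(2R,3S)-2-(2,6-dibromo-4-methoxycarbonylphenoxy)-3-hydroxy-3-(3,4,5-trimethoxyphenyl)propanoyl]-1,3-oxazolidin-2-one, via boron enolate 9 (not isolated), via boron aldolate 10 (not isolated)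
Conditions: Bu2BOTf, iPr2NEt, CH2Cl2, −78 → 0 °C; 8, −78 → 0 °C; then pH 7 buffer, MeOH, 30% H2O2, 0 °C
Reagents that add atoms: dibutylboron triflate CCCCB(CCCC)OS(=O)(=O)C(F)(F)F (Bu2B is in 9 and 10 only)
Why: Evans syn-aldol reaction, in which the (Z)-boron enolate reacts through a Zimmerman–Traxler chair on the face opposite the benzyl group of the (R)-auxiliary, setting C2 (R) and C3 (S) of the propanoyl chain as the syn (threo) pair that maps onto the trans-(2S,3S) dioxane.

**Step 5**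
Reactants: 11 the syn-aldol adduct
Product: 12 methyl 3,5-dibromo-4-{[(1S,2S)-1,3-dihydroxy-1-(3,4,5-trimethoxyphenyl)propan-2-yl]oxy}benzoate
Conditions: NaBH4, THF/H2O (3:1), 0 °C → rt
Reagents that add atoms: none
Why: Reductive cleavage of the N-acyloxazolidinone, whose imide carbonyl is far more electrophilic than the methyl benzoate, gives the primary alcohol and returns the auxiliary without touching either stereocentre.

**Step 6**
Reactants: 12 the threo diol
Product: 13 methyl 3,5-dibromo-4-{[(1S,2S)-1-hydroxy-1-(3,4,5-trimethoxyphenyl)-3-(trityloxy)propan-2-yl]oxy}benzoate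
Conditions: TrCl, Et3N, DMAP (cat.), CH2Cl2, rt
Reagents that add atoms: trityl chloride ClC(c1ccccc1)(c1ccccc1)c1ccccc1
Why: Selective tritylation (SN1 etherification) of the primary hydroxyl blocks the one competing nucleophile, and trityl cannot migrate to the neighbouring alkoxide in the basic next step.

**Step 7**
Reactants: 13 the trityl ether
Product: 14 methyl (2S,3S)-8-bromo-3-(3,4,5-trimethoxyphenyl)-2-[(trityloxy)methyl]-2,3-dihydro-1,4-benzodioxine-6-carboxylate
Conditions: CuI (10 mol%), 3,4,7,8-tetramethyl-1,10-phenanthroline (20 mol%), Cs2CO3, toluene, 110 °C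
Reagents that add atoms: none
Why: Intramolecular Ullmann-type Cu-catalysed O-arylation closes the six-membered dioxane onto either of the two equivalent ortho bromides, and since only the aryl C–Br bond is broken both stereocentres are retained and the threo (1S,2S) alcohol becomes the trans-(2S,3S) ring.

**Step 8**
Reactants: 14 the bromo benzodioxane
Product: 16 methyl (2S,3S)-8-hydroxy-3-(3,4,5-trimethoxyphenyl)-2-[(trityloxy)methyl]-2,3-dihydro-1,4-benzodioxine-6-carboxylate, via pinacol boronate 15 (not isolated)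
Conditions: B2pin2, Pd(dppf)Cl2 (5 mol%), KOAc, 1,4-dioxane, 90 °C; then NaBO3·4H2O, THF/H2O, rt
Reagents that add atoms: bis(pinacolato)diboron CC1(C)OB(OC1(C)C)B1OC(C)(C)C(C)(C)O1 (Bpin is in 15 only); sodium perborate [Na+].[O-]OB=O (the phenol oxygen of 16)
Why: Miyaura borylation of the remaining aryl bromide followed by mild oxidative C–B to C–O exchange installs the phenol without affecting the methyl ester, the trityl ether or the stereocentres.

**Step 9**
Reactants: 16 the trityl-protected phenol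
Product: 17 methyl (2S,3S)-8-hydroxy-2-(hydroxymethyl)-3-(3,4,5-trimethoxyphenyl)-2,3-dihydro-1,4-benzodioxine-6-carboxylate
Conditions: TsOH·H2O (cat.), MeOH/CH2Cl2 (1:1), rt
Reagents that add atoms: none
Why: Acid-catalysed methanolysis of the trityl ether (SN1 at the trityl carbon) frees the primary alcohol before any acid-sensitive enal is present.

**Step 10**
Reactants: 17 the hydroxy ester
Product: 18 [(2S,3S)-8-hydroxy-3-(3,4,5-trimethoxyphenyl)-2,3-dihydro-1,4-benzodioxine-2,6-diyl]dimethanol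
Conditions: DIBAL-H (5 equiv), THF, −78 → 0 °C; Rochelle salt work-up
Reagents that add atoms: none
Why: Hydride reduction of the aryl methyl ester to the benzylic alcohol, with the excess reagent covering the phenol and the free alcohol.

**Step 11**
Reactants: 18 the triol
Product: 19 (2S,3S)-8-hydroxy-2-(hydroxymethyl)-3-(3,4,5-trimethoxyphenyl)-2,3-dihydro-1,4-benzodioxine-6-carbaldehyde
Conditions: activated MnO2 (15 equiv), EtOAc, rt
Reagents that add atoms: none
Why: Chemoselective MnO2 oxidation converts only the benzylic alcohol to the aldehyde and leaves the aliphatic primary alcohol untouched.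

**Step 12**
Reactants: 19 the aryl aldehyde; 20 (triphenylphosphoranylidene)acetaldehyde
Product: 21 (E)-3-[(2S,3S)-8-hydroxy-2-(hydroxymethyl)-3-(3,4,5-trimethoxyphenyl)-2,3-dihydro-1,4-benzodioxin-6-yl]prop-2-enal
Conditions: toluene, 80 °C
Reagents that add atoms: none
Why: Wittig olefination with a stabilised formyl ylide gives the (E)-enal directly and tolerates the free phenol and alcohol.

**Compound list**
1 | methyl 3,5-dibromo-4-hydroxybenzoate | COC(=O)c1cc(Br)c(O)c(Br)c1 | starting material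
2 | tert-butyl bromoacetate | CC(C)(C)OC(=O)CBr | starting material
3 | methyl 3,5-dibromo-4-(2-tert-butoxy-2-oxoethoxy)benzoate | COC(=O)c1cc(Br)c(OCC(=O)OC(C)(C)C)c(Br)c1 | intermediate
4 | 2-[2,6-dibromo-4-(methoxycarbonyl)phenoxy]acetic acid | COC(=O)c1cc(Br)c(OCC(=O)O)c(Br)c1 | intermediate
5 | (R)-4-benzyl-1,3-oxazolidin-2-one | O=C1N[C@H](Cc2ccccc2)CO1 | starting material
6 | 2-[2,6-dibromo-4-(methoxycarbonyl)phenoxy]acetic pivalic anhydride (mixed anhydride) | COC(=O)c1cc(Br)c(OCC(=O)OC(=O)C(C)(C)C)c(Br)c1 | intermediate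
7 | methyl 4-{2-[(4R)-4-benzyl-2-oxo-1,3-oxazolidin-3-yl]-2-oxoethoxy}-3,5-dibromobenzoate | COC(=O)c1cc(Br)c(OCC(=O)N2C(=O)OC[C@H]2Cc2ccccc2)c(Br)c1 | intermediate
8 | 3,4,5-trimethoxybenzaldehyde | COc1cc(C=O)cc(OC)c1OC | starting material
9 | (Z)-dibutylboron enolate of 7 | COC(=O)c1cc(Br)c(O/C=C(\OB(CCCC)CCCC)N2C(=O)OC[C@H]2Cc2ccccc2)c(Br)c1 | intermediate
10 | dibutylboron aldolate (O-boryl form of 11) | COc1cc([C@H](OB(CCCC)CCCC)[C@H](C(=O)N2C(=O)OC[C@H]2Cc2ccccc2)Oc2c(Br)cc(C(=O)OC)cc2Br)cc(OC)c1OC | intermediate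
11 | (4R)-4-benzyl-3-[(2R,3S)-2-(2,6-dibromo-4-methoxycarbonylphenoxy)-3-hydroxy-3-(3,4,5-trimethoxyphenyl)propanoyl]-1,3-oxazolidin-2-one | COc1cc([C@H](O)[C@H](C(=O)N2C(=O)OC[C@H]2Cc2ccccc2)Oc2c(Br)cc(C(=O)OC)cc2Br)cc(OC)c1OC | intermediate
12 | methyl 3,5-dibromo-4-{[(1S,2S)-1,3-dihydroxy-1-(3,4,5-trimethoxyphenyl)propan-2-yl]oxy}benzoate | COc1cc([C@H](O)[C@H](CO)Oc2c(Br)cc(C(=O)OC)cc2Br)cc(OC)c1OC | intermediate
13 | methyl 3,5-dibromo-4-{[(1S,2S)-1-hydroxy-1-(3,4,5-trimethoxyphenyl)-3-(trityloxy)propan-2-yl]oxy}benzoate | COc1cc([C@H](O)[C@H](COC(c2ccccc2)(c2ccccc2)c2ccccc2)Oc2c(Br)cc(C(=O)OC)cc2Br)cc(OC)c1OC | intermediate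
14 | methyl (2S,3S)-8-bromo-3-(3,4,5-trimethoxyphenyl)-2-[(trityloxy)methyl]-2,3-dihydro-1,4-benzodioxine-6-carboxylate | COc1cc([C@@H]2Oc3cc(C(=O)OC)cc(Br)c3O[C@H]2COC(c2ccccc2)(c2ccccc2)c2ccccc2)cc(OC)c1OC | intermediate
15 | methyl (2S,3S)-8-(4,4,5,5-tetramethyl-1,3,2-dioxaborolan-2-yl)-3-(3,4,5-trimethoxyphenyl)-2-[(trityloxy)methyl]-2,3-dihydro-1,4-benzodioxine-6-carboxylate | COc1cc([C@@H]2Oc3cc(C(=O)OC)cc(B4OC(C)(C)C(C)(C)O4)c3O[C@H]2COC(c2ccccc2)(c2ccccc2)c2ccccc2)cc(OC)c1OC | intermediate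
16 | methyl (2S,3S)-8-hydroxy-3-(3,4,5-trimethoxyphenyl)-2-[(trityloxy)methyl]-2,3-dihydro-1,4-benzodioxine-6-carboxylate | COc1cc([C@@H]2Oc3cc(C(=O)OC)cc(O)c3O[C@H]2COC(c2ccccc2)(c2ccccc2)c2ccccc2)cc(OC)c1OC | intermediate
17 | methyl (2S,3S)-8-hydroxy-2-(hydroxymethyl)-3-(3,4,5-trimethoxyphenyl)-2,3-dihydro-1,4-benzodioxine-6-carboxylate | COc1cc([C@@H]2Oc3cc(C(=O)OC)cc(O)c3O[C@H]2CO)cc(OC)c1OC | intermediate
18 | [(2S,3S)-8-hydroxy-3-(3,4,5-trimethoxyphenyl)-2,3-dihydro-1,4-benzodioxine-2,6-diyl]dimethanol | COc1cc([C@@H]2Oc3cc(CO)cc(O)c3O[C@H]2CO)cc(OC)c1OC | intermediate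
19 | (2S,3S)-8-hydroxy-2-(hydroxymethyl)-3-(3,4,5-trimethoxyphenyl)-2,3-dihydro-1,4-benzodioxine-6-carbaldehyde | COc1cc([C@@H]2Oc3cc(C=O)cc(O)c3O[C@H]2CO)cc(OC)c1OC | intermediate
20 | (triphenylphosphoranylidene)acetaldehyde | O=CC=P(c1ccccc1)(c1ccccc1)c1ccccc1 | starting material
21 | (E)-3-[(2S,3S)-8-hydroxy-2-(hydroxymethyl)-3-(3,4,5-trimethoxyphenyl)-2,3-dihydro-1,4-benzodioxin-6-yl]prop-2-enal | COc1cc([C@@H]2Oc3cc(/C=C/C=O)cc(O)c3O[C@H]2CO)cc(OC)c1OC | target

**Totals and risks**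
Total step count: 12. Longest linear sequence: 12 steps (1 → 21); compounds 2, 5, 8 and 20 are bought and enter directly.

Most likely to fail, first: step 7. The copper-catalysed closure involves a hindered secondary benzylic alkoxide and could stall or give hydrodebromination. The fallback sets out from 13 and comes back at 16, closing the ring through the alkyl C–O bond instead of the aryl C–O bond.
- Mitsunobu esterification of 13 (4-nitrobenzoic acid, PPh3, DIAD, THF, 0 °C → rt) inverts the carbinol carbon and gives the (1R,2S) 4-nitrobenzoate F1.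
- K2CO3 in MeOH removes the ester to give the erythro alcohol F2.
- Twofold Miyaura borylation (B2pin2, Pd(dppf)Cl2, KOAc, dioxane, 90 °C) gives the bis(pinacol boronate) F3, which is oxidised without isolation (NaBO3·4H2O, THF/H2O) to the bis-phenol F4.
- Intramolecular Mitsunobu etherification of F4 (PPh3, DIAD, THF, 0 °C) displaces the activated benzylic oxygen with a second inversion. The two phenols are equivalent, so the only product is the trans compound 16, and the route goes on with step 9 (step 8 is then not needed).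

Second: step 8. Borylation of an aryl bromide ortho to the ring oxygen can give protodebromination or incomplete conversion. The fallback sets out from 14 and comes back at 16, replacing C–B formation and oxidation by a direct C–O cross-coupling. Coupling of 14 with (E)-benzaldoxime as hydroxide surrogate (tBuBrettPhos Pd G3, Cs2CO3, DMF, 80 °C) gives the O-aryl benzaldoxime F5, which fragments in the same flask to benzonitrile and the phenol 16.

Third: step 12. The formyl ylide can react sluggishly with the electron-rich hydroxy aldehyde or add a second time to the product enal. The fallback sets out from 19 and comes back at 21, building the enal by oxidation-state adjustment. Wittig reaction of 19 with ethyl (triphenylphosphoranylidene)acetate (toluene, 80 °C) gives the ethyl (E)-cinnamate F6, DIBAL-H (THF, −78 °C) reduces it to the (E)-allylic alcohol F7, and MnO2 (EtOAc, rt) oxidises only the allylic hydroxyl to give 21.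

**Further compounds**
F1 | step 7 | methyl 3,5-dibromo-4-{[(1R,2S)-1-(4-nitrobenzoyloxy)-1-(3,4,5-trimethoxyphenyl)-3-(trityloxy)propan-2-yl]oxy}benzoate | COc1cc([C@@H](OC(=O)c2ccc(cc2)[N+](=O)[O-])[C@H](COC(c2ccccc2)(c2ccccc2)c2ccccc2)Oc2c(Br)cc(C(=O)OC)cc2Br)cc(OC)c1OC
F2 | step 7 | methyl 3,5-dibromo-4-{[(1R,2S)-1-hydroxy-1-(3,4,5-trimethoxyphenyl)-3-(trityloxy)propan-2-yl]oxy}benzoate | COc1cc([C@@H](O)[C@H](COC(c2ccccc2)(c2ccccc2)c2ccccc2)Oc2c(Br)cc(C(=O)OC)cc2Br)cc(OC)c1OC
F3 | step 7 | methyl 4-{[(1R,2S)-1-hydroxy-1-(3,4,5-trimethoxyphenyl)-3-(trityloxy)propan-2-yl]oxy}-3,5-bis(4,4,5,5-tetramethyl-1,3,2-dioxaborolan-2-yl)benzoate | COc1cc([C@@H](O)[C@H](COC(c2ccccc2)(c2ccccc2)c2ccccc2)Oc2c(B3OC(C)(C)C(C)(C)O3)cc(C(=O)OC)cc2B4OC(C)(C)C(C)(C)O4)cc(OC)c1OC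
F4 | step 7 | methyl 3,5-dihydroxy-4-{[(1R,2S)-1-hydroxy-1-(3,4,5-trimethoxyphenyl)-3-(trityloxy)propan-2-yl]oxy}benzoate | COc1cc([C@@H](O)[C@H](COC(c2ccccc2)(c2ccccc2)c2ccccc2)Oc2c(O)cc(C(=O)OC)cc2O)cc(OC)c1OC
F5 | step 8 | methyl (2S,3S)-8-{[(E)-benzylideneamino]oxy}-3-(3,4,5-trimethoxyphenyl)-2-[(trityloxy)methyl]-2,3-dihydro-1,4-benzodioxine-6-carboxylate | COc1cc([C@@H]2Oc3cc(C(=O)OC)cc(O/N=C/c4ccccc4)c3O[C@H]2COC(c2ccccc2)(c2ccccc2)c2ccccc2)cc(OC)c1OC
F6 | step 12 | ethyl (E)-3-[(2S,3S)-8-hydroxy-2-(hydroxymethyl)-3-(3,4,5-trimethoxyphenyl)-2,3-dihydro-1,4-benzodioxin-6-yl]prop-2-enoate | COc1cc([C@@H]2Oc3cc(/C=C/C(=O)OCC)cc(O)c3O[C@H]2CO)cc(OC)c1OC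
F7 | step 12 | (E)-3-[(2S,3S)-8-hydroxy-2-(hydroxymethyl)-3-(3,4,5-trimethoxyphenyl)-2,3-dihydro-1,4-benzodioxin-6-yl]prop-2-en-1-ol | COc1cc([C@@H]2Oc3cc(/C=C/CO)cc(O)c3O[C@H]2CO)cc(OC)c1OC
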